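Lignan numbering: C7 and C7' are the benzylic CH groups, C8 is the carbinol carbon and C8' the CH of the ring fusion, and C9 (on C8) and C9' (on C8') are the OCH2 carbons. Ring A is C7'–O1–C9–C8–C8' and ring B is C7–O2–C9'–C8'–C8.
Enabling feature: in ring B the benzylic C7 sits directly on the oxygen-bearing quaternary C8 and reaches C9' only across O2. Excising O2 shrinks ring B to the cyclobutanone C7–C8–C8'–C9'(=O), a 2-aryl-3-oxy-cyclobutanone, which is the pattern a ketene leaves on an enol ether.
Cuts, in order: C9' back to the lactone level; O2 out (Baeyer–Villiger); C7–C8 and C8'–C9' together ([2+2]) to an aryl ketene and the C8=C8' enol silane of ring A; then the C7'–H bond (conjugate hydride), O1–C7' (cyclodehydration) and C8–C8' (Claisen).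
Forward: ring A is made first as an achiral furanone, the four-membered ring is fused onto C8–C8', oxygen insertion expands it to ring B, C9' is deoxygenated and the protecting groups are removed.
Stereochemistry: C7' comes from the chiral ligand on copper hydride. C8 and C8' come from ketene attack anti to the C7' aryl group with obligatory cis fusion. C7 is set by equilibrating the acidic α-aryl ketone to the exo isomer; it is kept with retention in the migration and is never ionised afterwards.

Key step: step 6

Abbreviation: Ar = 4-(benzyloxy)-3,5-dimethoxyphenyl.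
Assumption: (S)-DTBM-SEGPHOS is written as the ligand antipode that leads to (S)-8; the sense of induction on this substrate class is not established, and the equally available (R)-ligand is used if it proves opposite.

Step 1
Reactants: 1 acetosyringone [1-(4-hydroxy-3,5-dimethoxyphenyl)ethanone]; 2 benzyl bromide
Product: 3 1-[4-(benzyloxy)-3,5-dimethoxyphenyl]ethanone (ArCOCH3)
Conditions: K2CO3, DMF, 60 °C
Reagents that add atoms: benzyl bromide 2, BrCc1ccccc1
Why: Williamson etherification of the phenoxide installs a benzyl ether that tolerates the later amide base, hydride, peracid and Lewis acid steps and is removed by hydrogenolysis at the end.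

Step 2
Reactants: 3 ArCOCH3; 4 ethyl [(tert-butyldimethylsilyl)oxy]acetate
Product: 7 5-Ar-furan-3(2H)-one, via silyloxy diketone 5 (not isolated), via hydroxy diketone 6 (not isolated)
Conditions: LiN(SiMe3)2 (2.2 equiv), THF, −78 °C; 4, −78 → 0 °C; then 3 M aq HCl, 23 °C
Reagents that add atoms: none
Why: A crossed Claisen condensation of the methyl ketone enolate with a glycolate ester that has no leaving group on its α-carbon forms C8'–C8 (the second equivalent of base holds the product as its enolate), and aqueous acid then removes the silyl group and drives the known cyclodehydration of an α'-hydroxy 1,3-diketone to the 3(2H)-furanone, closing ring A at O1–C7'.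

Step 3
Reactants: 7 5-Ar-furan-3(2H)-one
Product: 8 (2S)-2-Ar-4-[(dimethylphenylsilyl)oxy]-2,5-dihydrofuran
Conditions: Cu(OAc)2 (5 mol %), (S)-DTBM-SEGPHOS (5.5 mol %), PhMe2SiH (1.5 equiv), toluene, catalyst aged with the silane before 7 is added, 0 °C; filtration through Et3N-deactivated silica
Reagents that add atoms: dimethylphenylsilane, C[SiH](C)c1ccccc1
Why: Proposed new method: the ligated copper hydride generated from Cu(OAc)2, the bisphosphine and the silane should deliver hydride to C7', the β-carbon of the cyclic vinylogous ester, on the enantioface left open by the ligand, and σ-bond metathesis of the oxygen-bound copper enolate with PhMe2SiH should then release the C8=C8' enol silane regiospecifically and regenerate the hydride, ring opening by loss of O1 being disfavoured because the C7'–O1 bond lies close to the nodal plane of the endocyclic enolate; the closest known reaction types are the asymmetric copper hydride 1,4-hydrosilylation of β,β-disubstituted cyclopentenones and of chromones and the [(Ph3P)CuH]6/PhMe2SiH reduction of enones to isolable silyl enol ethers, none of which has been shown on a 3(2H)-furanone.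

Step 4
Reactants: 9 (4-hydroxy-3,5-dimethoxyphenyl)acetic acid; 2 benzyl bromide
Product: 11 Ar-acetic acid (ArCH2CO2H), via benzyl ester 10 (not isolated)
Conditions: BnBr (2.3 equiv), K2CO3, DMF, 60 °C; then aq NaOH, MeOH, 50 °C; aq HCl
Reagents that add atoms: benzyl bromide 2, BrCc1ccccc1; sodium hydroxide, [Na+].[OH-]
Why: Exhaustive O-alkylation (Williamson ether and ester formation) followed by saponification in the same flask frees only the carboxylic acid, because aryl benzyl ethers are inert to hydroxide.

Step 5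
Reactants: 11 ArCH2CO2H
Product: 12 Ar-acetyl chloride (ArCH2COCl)
Conditions: (COCl)2, DMF (cat.), CH2Cl2, 0 → 23 °C; concentrated and used directly
Reagents that add atoms: oxalyl chloride, O=C(Cl)C(=O)Cl
Why: Acid chloride formation through the catalytic Vilsmeier-type chloroiminium species proceeds under mild conditions with only gaseous by-products and leaves the aryl ethers untouched.

Step 6
Reactants: 8 (2S)-2-Ar-4-[(dimethylphenylsilyl)oxy]-2,5-dihydrofuran; 12 ArCH2COCl
Product: 15 (1S,4S,5R,7R)-4,7-di-Ar-1-[(dimethylphenylsilyl)oxy]-3-oxabicyclo[3.2.0]heptan-6-one (7-exo aryl), via aryl ketene 13 (not isolated), via endo-aryl cycloadduct 14 (not isolated)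
Conditions: 8, iPr2NEt (3 equiv), toluene, 60 °C, 12 (2.5 equiv) added by syringe pump over 8 h; then DBU (0.2 equiv), 23 °C
Reagents that add atoms: none
Why: iPr2NEt strips HCl from 12 and the aryl ketene 13 so formed is intercepted by 8: C8', the nucleophilic terminus of the enol silane, bonds to the sp carbon of 13 (the future C9') in the plane of the ketene substituents and from its hydrogen side, and the enolate carbon (C7) of the short-lived zwitterion then bonds to the silyloxycarbenium carbon C8. The closest known reaction type is the thermal [2+2] cycloaddition of ketenes, including aldoketenes made in situ, with enol ethers and silyl enol ethers to give 3-oxy-substituted cyclobutanones. One ring is closed, the cyclobutanone C7–C8–C8'–C9', by an intermolecular cycloaddition whose final event is a 4-exo-trig collapse of the enolate on the oxocarbenium ion, and a four-membered ring on ring A can only be cis-fused. C8 and C8' are set together by the resident C7' centre, because its aryl group shields one face of the flat dihydrofuran and the first bond is made at the neighbouring C8'. C7 arises kinetically with the aryl group endo (14), and its acidic benzylic α-hydrogen lets catalytic DBU move it to the exo position of 15, cis to the C8 oxygen and clear of the concave side of ring A. The step needs regioselectivity, secured by the polarisation that the C8 oxygen imposes on the alkene, and chemoselectivity against ketene dimerisation, secured by slow addition of 12 so that 13 always meets an excess of 8.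

Step 7
Reactants: 15 exo-aryl cyclobutanone
Product: 16 (3R,3aS,6S,6aR)-3,6-di-Ar-3a-[(dimethylphenylsilyl)oxy]tetrahydro-1H,3H-furo[3,4-c]furan-1-one
Conditions: mCPBA, NaHCO3 (buffer), CH2Cl2, 0 → 23 °C
Reagents that add atoms: 3-chloroperbenzoic acid, OOC(=O)c1cccc(Cl)c1
Why: In this Baeyer–Villiger oxidation, which is fast for strained cyclobutanones, the benzylic C7 of the Criegee adduct is supported by the electron-rich aryl group and carries one β-oxygen fewer than C8', so it should migrate with retention, placing O2 between C7 and C9' and preserving the C7 configuration.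

Step 8
Reactants: 16 lactone
Product: 17 (3R,3aS,6S,6aR)-3,6-di-Ar-3a-[(dimethylphenylsilyl)oxy]tetrahydro-1H,3H-furo[3,4-c]furan-1-ol (lactol; both C9' anomers)
Conditions: iBu2AlH (1.2 equiv), CH2Cl2, −78 °C; aq potassium sodium tartrate
Reagents that add atoms: none
Why: Partial reduction of a γ-lactone at low temperature stops at the aluminium hemiacetal, which gives the lactol on work-up, and the new C9' centre is removed in the next step.

Step 9
Reactants: 17 lactol
Product: 18 (3R,3aS,6S,6aR)-3,6-di-Ar-3a-[(dimethylphenylsilyl)oxy]tetrahydro-1H,3H-furo[3,4-c]furan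
Conditions: Et3SiH (3 equiv), BF3·OEt2 (1.5 equiv), CH2Cl2, −78 °C
Reagents that add atoms: none
Why: In this ionic reduction of a lactol, BF3 ionises the anomeric C9'–OH to the O2-stabilised oxocarbenium ion and Et3SiH reduces it to CH2, so ring B is never opened and the benzylic C7–O2 and C7'–O1 bonds should stay intact at −78 °C.

Step 10
Reactants: 18 silyl ether
Product: 19 (3R,3aS,6S,6aR)-3,6-di-Ar-tetrahydro-1H,3H-furo[3,4-c]furan-3a-ol
Conditions: Bu4NF, AcOH, THF, 0 → 23 °C
Reagents that add atoms: none
Why: Fluoride-induced cleavage of the Si–O bond under acetic acid buffering frees the tertiary C8 hydroxyl without touching any stereocentre.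

Step 11
Reactants: 19 dibenzyl ether
Product: 20 8-hydroxysyringaresinol [(3R,3aS,6S,6aR)-3,6-bis(4-hydroxy-3,5-dimethoxyphenyl)tetrahydro-1H,3H-furo[3,4-c]furan-3a-ol; 7R,7'S,8S,8'R]
Conditions: H2 (1 atm), Pd/C, EtOAc, 23 °C, stopped after uptake of two equivalents of H2
Reagents that add atoms: none
Why: Catalytic hydrogenolysis of aryl benzyl ethers is much faster than cleavage of the ring C7–O2 and C7'–O1 bonds in a neutral solvent, so a monitored reaction should remove only the two benzyl groups.

Compound list
1 | acetosyringone, 1-(4-hydroxy-3,5-dimethoxyphenyl)ethanone | COc1cc(C(C)=O)cc(OC)c1O | starting material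
2 | benzyl bromide | BrCc1ccccc1 | starting material
3 | 1-[4-(benzyloxy)-3,5-dimethoxyphenyl]ethanone | COc1cc(C(C)=O)cc(OC)c1OCc1ccccc1 | intermediate
4 | ethyl [(tert-butyldimethylsilyl)oxy]acetate | CCOC(=O)CO[Si](C)(C)C(C)(C)C | starting material
5 | 1-[4-(benzyloxy)-3,5-dimethoxyphenyl]-4-[(tert-butyldimethylsilyl)oxy]butane-1,3-dione | COc1cc(C(=O)CC(=O)CO[Si](C)(C)C(C)(C)C)cc(OC)c1OCc1ccccc1 | intermediate
6 | 1-[4-(benzyloxy)-3,5-dimethoxyphenyl]-4-hydroxybutane-1,3-dione | COc1cc(C(=O)CC(=O)CO)cc(OC)c1OCc1ccccc1 | intermediate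
7 | 5-[4-(benzyloxy)-3,5-dimethoxyphenyl]furan-3(2H)-one | COc1cc(C2=CC(=O)CO2)cc(OC)c1OCc1ccccc1 | intermediate
8 | (2S)-2-[4-(benzyloxy)-3,5-dimethoxyphenyl]-4-[(dimethylphenylsilyl)oxy]-2,5-dihydrofuran | COc1cc([C@H]2OCC(O[Si](C)(C)c3ccccc3)=C2)cc(OC)c1OCc1ccccc1 | intermediate
9 | (4-hydroxy-3,5-dimethoxyphenyl)acetic acid | COc1cc(CC(=O)O)cc(OC)c1O | starting material
10 | benzyl [4-(benzyloxy)-3,5-dimethoxyphenyl]acetate | COc1cc(CC(=O)OCc2ccccc2)cc(OC)c1OCc1ccccc1 | intermediate
11 | [4-(benzyloxy)-3,5-dimethoxyphenyl]acetic acid | COc1cc(CC(=O)O)cc(OC)c1OCc1ccccc1 | intermediate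
12 | [4-(benzyloxy)-3,5-dimethoxyphenyl]acetyl chloride | COc1cc(CC(=O)Cl)cc(OC)c1OCc1ccccc1 | intermediate
13 | [4-(benzyloxy)-3,5-dimethoxyphenyl]ketene | O=C=Cc1cc(OC)c(OCc2ccccc2)c(OC)c1 | intermediate
14 | (1S,4S,5R,7S)-4,7-bis[4-(benzyloxy)-3,5-dimethoxyphenyl]-1-[(dimethylphenylsilyl)oxy]-3-oxabicyclo[3.2.0]heptan-6-one (7-endo aryl) | COc1cc([C@H]2OC[C@]3(O[Si](C)(C)c4ccccc4)[C@H](c4cc(OC)c(OCc5ccccc5)c(OC)c4)C(=O)[C@H]23)cc(OC)c1OCc1ccccc1 | intermediate
15 | (1S,4S,5R,7R)-4,7-bis[4-(benzyloxy)-3,5-dimethoxyphenyl]-1-[(dimethylphenylsilyl)oxy]-3-oxabicyclo[3.2.0]heptan-6-one (7-exo aryl) | COc1cc([C@H]2OC[C@]3(O[Si](C)(C)c4ccccc4)[C@@H](c4cc(OC)c(OCc5ccccc5)c(OC)c4)C(=O)[C@H]23)cc(OC)c1OCc1ccccc1 | intermediate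
16 | (3R,3aS,6S,6aR)-3,6-bis[4-(benzyloxy)-3,5-dimethoxyphenyl]-3a-[(dimethylphenylsilyl)oxy]tetrahydro-1H,3H-furo[3,4-c]furan-1-one | COc1cc([C@H]2OC[C@]3(O[Si](C)(C)c4ccccc4)[C@@H](c4cc(OC)c(OCc5ccccc5)c(OC)c4)OC(=O)[C@H]23)cc(OC)c1OCc1ccccc1 | intermediate
17 | (3R,3aS,6S,6aR)-3,6-bis[4-(benzyloxy)-3,5-dimethoxyphenyl]-3a-[(dimethylphenylsilyl)oxy]tetrahydro-1H,3H-furo[3,4-c]furan-1-ol, anomeric mixture at C1 (C9') | COc1cc([C@H]2OC[C@]3(O[Si](C)(C)c4ccccc4)[C@@H](c4cc(OC)c(OCc5ccccc5)c(OC)c4)OC(O)[C@H]23)cc(OC)c1OCc1ccccc1 | intermediate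
18 | (3R,3aS,6S,6aR)-3,6-bis[4-(benzyloxy)-3,5-dimethoxyphenyl]-3a-[(dimethylphenylsilyl)oxy]tetrahydro-1H,3H-furo[3,4-c]furan | COc1cc([C@H]2OC[C@]3(O[Si](C)(C)c4ccccc4)[C@@H](c4cc(OC)c(OCc5ccccc5)c(OC)c4)OC[C@H]23)cc(OC)c1OCc1ccccc1 | intermediate
19 | (3R,3aS,6S,6aR)-3,6-bis[4-(benzyloxy)-3,5-dimethoxyphenyl]tetrahydro-1H,3H-furo[3,4-c]furan-3a-ol | COc1cc([C@H]2OC[C@]3(O)[C@@H](c4cc(OC)c(OCc5ccccc5)c(OC)c4)OC[C@H]23)cc(OC)c1OCc1ccccc1 | intermediate
20 | 8-hydroxysyringaresinol, (3R,3aS,6S,6aR)-3,6-bis(4-hydroxy-3,5-dimethoxyphenyl)tetrahydro-1H,3H-furo[3,4-c]furan-3a-ol | COc1cc([C@H]2OC[C@]3(O)[C@@H](c4cc(OC)c(O)c(OC)c4)OC[C@H]23)cc(OC)c1O | target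

Total step count: 11.
Longest linear sequence: 9 steps (1, 2, 3, 6, 7, 8, 9, 10, 11) from acetosyringone 1; steps 4 and 5 form the second branch.

Steps most likely to fail

**Step 3 (new method).**
- **Risk:** hydride transfer itself may fail. The copper enolate could deprotonate the acidic C9 methylene of 7, leading to aromatising dehydrogenative silylation. σ-Bond metathesis with a tertiary silane could be slow. Enantioface discrimination at an aryl/alkoxy-substituted β-carbon could be weak.
- **Fallback:** it uses only known reactions, sets out from benzyl bromide 2 and returns at 8. Commercial syringaldehyde is O-benzylated with 2 (K2CO3, DMF) to 4-(benzyloxy)-3,5-dimethoxybenzaldehyde F1. Chiral phosphoric acid-catalysed propargylation with allenylboronic acid pinacol ester then sets C7' in (1S)-1-[4-(benzyloxy)-3,5-dimethoxyphenyl]but-3-yn-1-ol F2; the catalyst is the antipode of 3,3'-bis(2,4,6-triisopropylphenyl)-1,1'-binaphthyl-2,2'-diyl hydrogen phosphate that gives the S alcohol, in toluene with 4 Å sieves at −20 °C. Gold-catalysed oxidation of the terminal alkyne with intramolecular O–H capture of the α-oxo carbene (Ph3PAuNTf2, 3,5-dichloropyridine N-oxide, MsOH, ClCH2CH2Cl, 23 °C) closes ring A as (5S)-5-[4-(benzyloxy)-3,5-dimethoxyphenyl]dihydrofuran-3(2H)-one F3. Kinetic deprotonation at C8', away from the ring oxygen as in the preparation of 2,5-dihydrofuran-3-yl triflate from tetrahydrofuran-3-one, with LiN(SiMe3)2 in the presence of PhMe2SiCl (THF, −78 °C) gives 8.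

**Step 6 (key step).**
- **Risk:** dimerisation and amine-mediated oligomerisation of the aldoketene may outrun its addition to the hindered trisubstituted enol silane. Silyl transfer within the zwitterion may divert the reaction to simple C-acylation.
- **Fallback:** the same ketene is generated by a photochemical Wolff rearrangement in a neutral medium instead of by base-induced elimination. It sets out from 3 (with 8) and returns at 15. Ketone 3 is trifluoroacetylated (LiN(SiMe3)2, CF3CO2CH2CF3, THF, −78 °C) to 1-[4-(benzyloxy)-3,5-dimethoxyphenyl]-4,4,4-trifluorobutane-1,3-dione F4. Detrifluoroacetylative diazo transfer (MsN3, Et3N, H2O, MeCN) gives 1-[4-(benzyloxy)-3,5-dimethoxyphenyl]-2-diazoethanone F5. Irradiation of F5 (blue LEDs, toluene, 23 °C) in the presence of 8 releases 13 at a low stationary concentration with no amine, ammonium salt or acid chloride present. Cycloadduct 14 is then equilibrated with DBU to 15 as in the main route.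

**Step 7.**
- **Risk:** competing migration of the ring-fusion carbon C8' would insert oxygen on the wrong side of the carbonyl group. Acid-triggered opening of the donor–acceptor cyclobutanone may also erode the material.
- **Fallback:** acidity replaces migratory aptitude as the regiochemical control. It sets out from 15 and returns at 16. Deprotonation at the more acidic benzylic C7 (LiN(SiMe3)2, Me3SiCl, THF, −78 °C) gives the C7=C9' trimethylsilyl enol ether of 15 F6. Ozonolysis with one equivalent of O3 (CH2Cl2, −78 °C; Me2S) cleaves only this bond to (2S,3R,4S)-4-[4-(benzyloxy)-3,5-dimethoxybenzoyl]-2-[4-(benzyloxy)-3,5-dimethoxyphenyl]-4-[(dimethylphenylsilyl)oxy]tetrahydrofuran-3-carboxylic acid F7. NaBH4 reduction of the aryl ketone (MeOH, −20 °C) under polar Felkin–Anh control (hydride anti to the C8–O bond, carbonyl oxygen next to the larger C8') should give the (R)-carbinol, (2S,3R,4S)-4-[(R)-[4-(benzyloxy)-3,5-dimethoxyphenyl](hydroxy)methyl]-2-[4-(benzyloxy)-3,5-dimethoxyphenyl]-4-[(dimethylphenylsilyl)oxy]tetrahydrofuran-3-carboxylic acid F8. This hydroxy acid lactonises on mild acidification to 16.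

Further compounds
F1 | step 3 | 4-(benzyloxy)-3,5-dimethoxybenzaldehyde | COc1cc(C=O)cc(OC)c1OCc1ccccc1
F2 | step 3 | (1S)-1-[4-(benzyloxy)-3,5-dimethoxyphenyl]but-3-yn-1-ol | COc1cc([C@@H](O)CC#C)cc(OC)c1OCc1ccccc1
F3 | step 3 | (5S)-5-[4-(benzyloxy)-3,5-dimethoxyphenyl]dihydrofuran-3(2H)-one | COc1cc([C@H]2OCC(=O)C2)cc(OC)c1OCc1ccccc1
F4 | step 6 | 1-[4-(benzyloxy)-3,5-dimethoxyphenyl]-4,4,4-trifluorobutane-1,3-dione | COc1cc(C(=O)CC(=O)C(F)(F)F)cc(OC)c1OCc1ccccc1
F5 | step 6 | 1-[4-(benzyloxy)-3,5-dimethoxyphenyl]-2-diazoethanone | COc1cc(C(=O)C=[N+]=[N-])cc(OC)c1OCc1ccccc1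
F6 | step 7 | C7=C9' trimethylsilyl enol ether of 15 (C7', C8 and C8' as in 15) | COc1cc([C@H]2OC[C@]3(O[Si](C)(C)c4ccccc4)C(c4cc(OC)c(OCc5ccccc5)c(OC)c4)=C(O[Si](C)(C)C)[C@H]23)cc(OC)c1OCc1ccccc1
F7 | step 7 | (2S,3R,4S)-4-[4-(benzyloxy)-3,5-dimethoxybenzoyl]-2-[4-(benzyloxy)-3,5-dimethoxyphenyl]-4-[(dimethylphenylsilyl)oxy]tetrahydrofuran-3-carboxylic acid | COc1cc([C@H]2OC[C@](O[Si](C)(C)c3ccccc3)(C(=O)c3cc(OC)c(OCc4ccccc4)c(OC)c3)[C@@H]2C(=O)O)cc(OC)c1OCc1ccccc1
F8 | step 7 | (2S,3R,4S)-4-[(R)-[4-(benzyloxy)-3,5-dimethoxyphenyl](hydroxy)methyl]-2-[4-(benzyloxy)-3,5-dimethoxyphenyl]-4-[(dimethylphenylsilyl)oxy]tetrahydrofuran-3-carboxylic acid | COc1cc([C@H]2OC[C@](O[Si](C)(C)c3ccccc3)([C@H](O)c3cc(OC)c(OCc4ccccc4)c(OC)c3)[C@@H]2C(=O)O)cc(OC)c1OCc1ccccc1
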